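**Strategy**

The route rests on cutting the cyclohexa-2,5-dienone ring (C1 carbonyl, C2 allyl-bearing, C3–H, quaternary C4, C5 methoxy-bearing, C6–H) at C2=C3 and at C6–C1. The key step exploits that the vinylogous ester C5(OMe)=C6–C1=O is the methanol adduct of an ynone and that the enone C2=C3–C1=O is an aldol condensation product. Three components are therefore joined in one flask: a non-enolisable alkynyl aldehyde that already carries the C4 stereocentre, pent-4-enoyl chloride and methanol. Acylation of the alkyne terminus forms C6–C1, methanol adds at C5, and the C2 enolate condenses with the C3 aldehyde. The stereocentre comes from an enantioselective alkynylation of an α-keto ester.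

Key step: step 6

Assumption: the facial sense of the Zn(OTf)2/amino alcohol alkynylation on this conjugated α-keto ester is not predicted here; the ligand enantiomer used is the one that delivers the alkyne to the face giving 6.

**Route**

Step 1
Reactants: 1 3,4-dimethoxybenzaldehyde; 2 2-oxobutanoic acid
Product: 3 (3E)-4-(3,4-dimethoxyphenyl)-3-methyl-2-oxobut-3-enoic acid
Conditions: KOH, MeOH–H2O, 0 °C → rt; then aq. HCl
Reagents that add atoms: none
Why: Claisen–Schmidt (crossed aldol) condensation in which the C3 methylene of the keto acid dianion adds to the non-enolisable aryl aldehyde and E1cB loss of water should give the thermodynamic (E)-alkene, aryl trans to the keto carbonyl.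

Step 2
Reactants: 3 (3E)-4-(3,4-dimethoxyphenyl)-3-methyl-2-oxobut-3-enoic acid
Product: 4 methyl (3E)-4-(3,4-dimethoxyphenyl)-3-methyl-2-oxobut-3-enoate
Conditions: MeI, K2CO3, DMF, rt
Reagents that add atoms: iodomethane, CI
Why: SN2 O-alkylation of the carboxylate (ester formation) under mild base, which should leave the conjugated keto group and the alkene geometry untouched.

Step 3
Reactants: 4 methyl (3E)-4-(3,4-dimethoxyphenyl)-3-methyl-2-oxobut-3-enoate; 5 ethynyltrimethylsilane
Product: 6 methyl (2S,3E)-4-(3,4-dimethoxyphenyl)-2-hydroxy-3-methyl-2-[(trimethylsilyl)ethynyl]but-3-enoate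
Conditions: Zn(OTf)2 (20 mol%), threo-3-(tert-butyldimethylsilyloxy)-2-(dimethylamino)-1-(4-nitrophenyl)propan-1-ol (22 mol%) of the handedness that delivers 6, Et3N (30 mol%), toluene, 70 °C, sealed tube
Reagents that add atoms: none
Why: Catalytic enantioselective alkynylation of an α-keto ester, in which the zinc acetylide formed in situ adds 1,2 to the activated ketone inside the chiral zinc amino alkoxide complex, so that the ligand (reagent control) sets the quaternary carbinol centre.

Step 4
Reactants: 6 methyl (2S,3E)-4-(3,4-dimethoxyphenyl)-2-hydroxy-3-methyl-2-[(trimethylsilyl)ethynyl]but-3-enoate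
Product: 8 methyl (2R,3E)-4-(3,4-dimethoxyphenyl)-2-ethynyl-2-methoxy-3-methylbut-3-enoate, via silyl methyl ether 7 (not isolated)
Conditions: NaH, MeI, THF–DMF, 0 °C → rt; then MeOH, K2CO3, rt
Reagents that add atoms: iodomethane, CI
Why: Williamson ether synthesis on the tertiary sodium alkoxide, with the silyl group shielding the alkyne from C-methylation, followed by methanolysis of the alkynyl C–Si bond in the same flask; the centre bears no hydrogen and cannot epimerise (the descriptor changes only because the substituent priorities change).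

Step 5
Reactants: 8 methyl (2R,3E)-4-(3,4-dimethoxyphenyl)-2-ethynyl-2-methoxy-3-methylbut-3-enoate
Product: 9 (2R,3E)-4-(3,4-dimethoxyphenyl)-2-ethynyl-2-methoxy-3-methylbut-3-enal
Conditions: i-Bu2AlH (1.2 equiv), CH2Cl2, −78 °C; aq. potassium sodium tartrate
Reagents that add atoms: none
Why: Partial reduction of an α-alkoxy ester, in which the chelated tetrahedral aluminium hemiacetal should persist at −78 °C and release the aldehyde only on work-up.

Step 6
Reactants: 9 (2R,3E)-4-(3,4-dimethoxyphenyl)-2-ethynyl-2-methoxy-3-methylbut-3-enal; 10 pent-4-enoyl chloride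
Product: 14 (4S)-4-[(1E)-1-(3,4-dimethoxyphenyl)prop-1-en-2-yl]-4,5-dimethoxy-2-(prop-2-en-1-yl)cyclohexa-2,5-dien-1-one, via ynone 11 (not isolated), via β-methoxy enone 12 (not isolated), via aldol adduct 13 (not isolated)
Conditions: PdCl2(PPh3)2 (2 mol%), CuI (4 mol%), Et3N (1.1 equiv), THF, rt; then MeOH, K2CO3 (3 equiv), rt → 50 °C
Reagents that add atoms: methanol, CO
Why: Oxidative addition of 10 to zerovalent palladium and transmetalation with the copper acetylide of 9 (acyl Sonogashira coupling) should form the C6–C1 bond of ynone 11; methoxide from K2CO3/MeOH then adds to the ynone β-carbon C5 (oxa-Michael addition) to give vinylogous ester 12, whose C2 enolate attacks the C3 aldehyde and loses water by E1cB to form C2=C3. The closest known reaction type is the one-pot coupling–addition–cyclocondensation sequence of acid chlorides, terminal alkynes and a nucleophile, ending here in a Robinson-type aldol cyclodehydration of a 1,5-dicarbonyl compound. The six-membered ring closes by a 6-(enolendo)-exo-trig aldol addition. No stereocentre is created: C4 was set in step 3, bears no hydrogen and sits next to a non-enolisable aldehyde, so it cannot epimerise, and the two transient centres of 13 disappear on dehydration. The step needs the (E) geometry at C5=C6 (C4 cis to C1) and C2 as the only carbon nucleophile; reversible methoxide addition–elimination interconverts the enone isomers so that only the cyclisable one is drained, and C2 is the only enolisable position of 12.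

**Compound list**

1 | 3,4-dimethoxybenzaldehyde | COc1ccc(C=O)cc1OC | starting material
2 | 2-oxobutanoic acid | CCC(=O)C(=O)O | starting material
3 | (3E)-4-(3,4-dimethoxyphenyl)-3-methyl-2-oxobut-3-enoic acid | OC(=O)C(=O)/C(C)=C/c1ccc(OC)c(OC)c1 | intermediate
4 | methyl (3E)-4-(3,4-dimethoxyphenyl)-3-methyl-2-oxobut-3-enoate | COC(=O)C(=O)/C(C)=C/c1ccc(OC)c(OC)c1 | intermediate
5 | ethynyltrimethylsilane | C#C[Si](C)(C)C | starting material
6 | methyl (2S,3E)-4-(3,4-dimethoxyphenyl)-2-hydroxy-3-methyl-2-[(trimethylsilyl)ethynyl]but-3-enoate | COC(=O)[C@](O)(/C(C)=C/c1ccc(OC)c(OC)c1)C#C[Si](C)(C)C | intermediate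
7 | methyl (2S,3E)-4-(3,4-dimethoxyphenyl)-2-methoxy-3-methyl-2-[(trimethylsilyl)ethynyl]but-3-enoate | COC(=O)[C@](OC)(/C(C)=C/c1ccc(OC)c(OC)c1)C#C[Si](C)(C)C | intermediate
8 | methyl (2R,3E)-4-(3,4-dimethoxyphenyl)-2-ethynyl-2-methoxy-3-methylbut-3-enoate | COC(=O)[C@](OC)(/C(C)=C/c1ccc(OC)c(OC)c1)C#C | intermediate
9 | (2R,3E)-4-(3,4-dimethoxyphenyl)-2-ethynyl-2-methoxy-3-methylbut-3-enal | O=C[C@](OC)(/C(C)=C/c1ccc(OC)c(OC)c1)C#C | intermediate
10 | pent-4-enoyl chloride | C=CCCC(=O)Cl | starting material
11 | (2S)-2-[(1E)-1-(3,4-dimethoxyphenyl)prop-1-en-2-yl]-2-methoxy-5-oxonon-8-en-3-ynal | O=C[C@](OC)(/C(C)=C/c1ccc(OC)c(OC)c1)C#CC(=O)CCC=C | intermediate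
12 | (2S,3E)-2-[(1E)-1-(3,4-dimethoxyphenyl)prop-1-en-2-yl]-2,3-dimethoxy-5-oxonona-3,8-dienal (in equilibrium with its 3Z isomer) | O=C[C@](OC)(/C(C)=C/c1ccc(OC)c(OC)c1)/C(OC)=C\C(=O)CCC=C | intermediate
13 | (4R)-4-[(1E)-1-(3,4-dimethoxyphenyl)prop-1-en-2-yl]-5-hydroxy-3,4-dimethoxy-6-(prop-2-en-1-yl)cyclohex-2-en-1-one (mixture at C5 and C6) | C=CCC1C(O)[C@](OC)(/C(C)=C/c2ccc(OC)c(OC)c2)C(OC)=CC1=O | intermediate
14 | (4S)-4-[(1E)-1-(3,4-dimethoxyphenyl)prop-1-en-2-yl]-4,5-dimethoxy-2-(prop-2-en-1-yl)cyclohexa-2,5-dien-1-one | C=CCC1=C[C@](OC)(/C(C)=C/c2ccc(OC)c(OC)c2)C(OC)=CC1=O | target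

**Totals**

Total step count: 6. Longest linear sequence: 6 steps (1 and 2 to 14).

**Steps most likely to fail**

Step 6. The formyl group may be lost by alkoxide-induced C–C cleavage (a vinylogous retro-Claisen process) at the ynone or vinylogous ester stage, or the sequence may stall before dehydration. The fallback sets out from 9 and returns at 14; it gives up the domino so that no alkoxide meets the aldehyde, and it makes C2=C3 by a directed aldol followed by a separate elimination. Compounds 9 and 10 are coupled as above (PdCl2(PPh3)2, CuI, Et3N, THF) and ynone 11 is isolated. Methanol is added under neutral phosphine catalysis (PBu3 cat., MeOH, CH2Cl2) to give 12, with the geometric isomers equilibrated by a trace of iodine. Soft enolisation (n-Bu2BOTf, i-Pr2NEt, CH2Cl2, −78 → 0 °C) should give the cyclic aldol 13. Mesylation (MsCl, Et3N, CH2Cl2, 0 °C) gives (6R)-6-[(1E)-1-(3,4-dimethoxyphenyl)prop-1-en-2-yl]-5,6-dimethoxy-3-oxo-2-(prop-2-en-1-yl)cyclohex-4-en-1-yl methanesulfonate F1, and DBU at rt eliminates it to 14.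

Step 3. Facial discrimination may be poor, or 1,2-addition slow, at the hindered conjugated keto group. The fallback sets out from 4 and returns at 6, replacing asymmetric catalysis by resolution. Addition of Me3SiC≡CMgBr (THF, −78 °C) gives racemic methyl (3E)-4-(3,4-dimethoxyphenyl)-2-hydroxy-3-methyl-2-[(trimethylsilyl)ethynyl]but-3-enoate F2, which is separated by preparative chromatography on a chiral stationary phase to give 6; the other enantiomer is set aside.

Step 5. Over-reduction to the primary alcohol, or incomplete conversion of the hindered ester, may occur. The fallback sets out from 8 and returns at 9 by a two-step redox detour. LiAlH4 (THF, 0 °C) gives (2R,3E)-4-(3,4-dimethoxyphenyl)-2-ethynyl-2-methoxy-3-methylbut-3-en-1-ol F3, and Dess–Martin periodinane (NaHCO3, CH2Cl2, rt) oxidises it to 9.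

**Further compounds**

F1 | step 6 | (6R)-6-[(1E)-1-(3,4-dimethoxyphenyl)prop-1-en-2-yl]-5,6-dimethoxy-3-oxo-2-(prop-2-en-1-yl)cyclohex-4-en-1-yl methanesulfonate (mixture at C1 and C2) | C=CCC1C(OS(C)(=O)=O)[C@](OC)(/C(C)=C/c2ccc(OC)c(OC)c2)C(OC)=CC1=O
F2 | step 3 | racemic methyl (3E)-4-(3,4-dimethoxyphenyl)-2-hydroxy-3-methyl-2-[(trimethylsilyl)ethynyl]but-3-enoate | COC(=O)C(O)(/C(C)=C/c1ccc(OC)c(OC)c1)C#C[Si](C)(C)C
F3 | step 5 | (2R,3E)-4-(3,4-dimethoxyphenyl)-2-ethynyl-2-methoxy-3-methylbut-3-en-1-ol | OC[C@](OC)(/C(C)=C/c1ccc(OC)c(OC)c1)C#C
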